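Count in millimoles per litre and the impurity stops being a small correction: this flask is charged with 0.22 mM of free catalyst and 0.11 mM of impurity, which is half of it.

the same everywhere: left-handed substrate 0.30 M; right-handed substrate 0.30 M; racemization catalyst 7.5 mM; impurity 0.11 mM

| charge | coupling partner | free catalyst | remark | time |
|---|---|---|---|---|
| elm | 1.2 M | 0.31 mM | run made earlier |  |
| birch | 1.2 M | 0.48 mM | run made earlier |  |
| flask | 1.20 M | 0.22 mM |  | 20 min |

| run | time / min | left-handed product / % | right-handed product / % | left-handed substrate / % |
|---|---|---|---|---|
| elm | 2.50 | 30.3 | 13.3 | 20.6 |
| elm | 8.00 | 41.6 | 20.9 | 12.3 |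
| elm | 12.0 | 45.3 | 22.3 | 10.6 |
| elm | 20.0 | 48.2 | 25.2 | 10.2 |
| birch | 2.50 | 40.3 | 20.6 | 10.4 |
| birch | 8.00 | 49.0 | 30.4 | 5.3 |
| birch | 12.0 | 50.7 | 32.1 | 4.7 |
| birch | 20.0 | 52.9 | 32.9 | 3.4 |

(readings scatter by 0.5 percentage points)

* excess of left-handed product over right-handed product in the product at 25 s
* excess of left-handed product over right-handed product in the product at 20 min
* part of the left-handed substrate and right-handed substrate charged together that has reacted at 20 min

- free catalyst is single-handed; left-handed substrate and right-handed substrate are mirror images of each other, charged as a racemate, each of them at the stated concentration
- steps that have been proposed: coupling partner + free catalyst + left-handed substrate -> free catalyst + left-handed product; coupling partner + free catalyst + right-handed substrate -> free catalyst + right-handed product; left-handed substrate + racemization catalyst <-> right-handed substrate + racemization catalyst; coupling partner <-> dormant form; free catalyst + impurity -> spent catalyst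
- an excess is the difference of the two amounts in percent of their sum
- an excess is below zero if the other one leads

Suppose the proposed step takes one free catalyst per impurity. The working catalyst is then c(free catalyst) − c(impurity), and I fold the charges into w = 0.550, the working ratio: working catalyst of this flask over that of elm. If time constants of substrate loss go inversely with working catalyst, w multiplies each logarithmic loss, ln(starting amount / amount left), at equal clock time.

Birch tests this. Working catalyst predicts a ratio to elm of 1.85 and raw catalyst 1.55, while left-handed substrate at 2.50 min reads 1.77.

Late on, one number strains. Elm's losses at 20.0 min are 1.59 (left-handed) and 1.11 (right-handed). Scaled to birch they give 91.0% reacted against 85.8% read. Scaled down to this flask they give 52.1%, which I take as a low figure. Elm passes that conversion between its first two readings, so I bracket eb by their excesses, 33.1% to 39.0%. If catalyst multiplies both handed rates alike, w cancels from the early excess. Elm's first reading gives an apparent selectivity factor of 2.65, but by then elm holds 35.8% of right-handed substrate against 20.6% of left-handed, and any racemization over those 2.50 min refills the left-handed substrate and pulls this factor down. So I take 45.2% as a low figure for ea.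

The forecast, higher than my conversion, says 48.5%, 37% and 59%, on the ground that “The flask has about 0.11 mM net, so I scale exposure by about 0.6”.

The simulation gives 48.3%, 38.0% and 57.0%.

    coupling partner + free catalyst + left-handed substrate → free catalyst + left-handed product (k = 40.0 M⁻² s⁻¹)
    coupling partner + free catalyst + right-handed substrate → free catalyst + right-handed product (k = 13.4 M⁻² s⁻¹)
    left-handed substrate + racemization catalyst ⇌ right-handed substrate + racemization catalyst, rate k3*[racemization catalyst]*[left-handed substrate] forward; the back reaction follows from the equilibrium constant (k = 0.0746 M⁻¹ s⁻¹)
    coupling partner ⇌ dormant form (K = 7.80, k = 0.00368 s⁻¹)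
    free catalyst + impurity → spent catalyst (k = 30500 M⁻¹ s⁻¹)

The forward passage of coupling partner into dormant form runs 1.4 times its use with left-handed substrate at the start and 7.9 times at the end. This flask ends with 7.3% of its coupling partner against 51% of its right-handed substrate. In a neighbour flask with 4.4 × 10⁻⁵ M of impurity and otherwise this recipe, w rises from 0.550 to 0.880, and the same scaling gives 68.8% reacted; the simulation gives 69.6%.

(The numbers in the tables are calculated with made-up constants; the scatter is artificial.)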